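## Retrosynthetic overview

1. Target 11 ⇐ dienoic acid 10: one oxidative Pd(II) step closes the butenolide (C6–O) and places the acetate on C13 (C13–O); this is the last ring formed.
2. 10 ⇐ tertiary carbinol 6: allylic oxidation of the C12 methyl to CO2H and dehydration to the C6=C7 olefin.
3. 6 ⇐ allylic alcohol 3: hydroxy-directed singlet-oxygen ene reaction (C7–O, isopropenyl unmasked) and C8 tigloylation.
4. 3 ⇐ germacrone 1: catalyst-controlled double epoxidation (both oxiranes first; sets C1, C10, C4, C5) and CBS reduction (sets C8).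
5. Ring order: the ten-membered carbocycle is bought with germacrone, then two oxiranes (step 1), then the butenolide (step 8); no C–C bond is made.

Assumption: germacrone (bulk constituent of Geranium macrorrhizum and Curcuma oils) is taken as a cheap commercial starting material; germacrane numbering is used (ring C1–C10, side chain C11–C13, C14 on C10, C15 on C4).

## Route

Step 1
Reactants: 1 germacrone
Product: 2 (1R,4R,5R,10R)-1,10:4,5-diepoxygermacr-7(11)-en-8-one
Conditions: Shi ketone (D-fructose-derived, 30 mol%), Oxone, K2CO3, Bu4NHSO4 (cat.), MeCN–DMM/aq. Na2B4O7–EDTA, 0 °C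
Reagents that add atoms: Oxone (potassium peroxymonosulfate) [K+].[O-]S(=O)(=O)OO
Why: Shi asymmetric epoxidation: the chiral dioxirane attacks each (E)-trisubstituted ring olefin on its exposed outer face through the spiro transition state that gives the (R,R)-oxirane, and because the planar-chiral ring conformers interconvert the catalyst selects the matched faces and so sets C1, C10, C4 and C5, while the tetrasubstituted, carbonyl-deactivated 7(11)-olefin is left untouched.

Step 2
Reactants: 2 (1R,4R,5R,10R)-1,10:4,5-diepoxygermacr-7(11)-en-8-one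
Product: 3 (1R,4R,5R,8S,10R)-1,10:4,5-diepoxygermacr-7(11)-en-8-ol
Conditions: (R)-Me-CBS (20 mol%), catecholborane, toluene, −78 °C; MeOH, aq. NaHCO3
Reagents that add atoms: none
Why: Corey–Bakshi–Shibata reduction: catalyst-controlled 1,2-hydride delivery with the fully substituted alkenyl carbon C7 as the large group and the C9 methylene as the small group gives the 8S carbinol.

Step 3
Reactants: 3 (1R,4R,5R,8S,10R)-1,10:4,5-diepoxygermacr-7(11)-en-8-ol
Product: 5 (1R,4R,5R,7S,8S,10R)-1,10:4,5-diepoxygermacr-11(13)-ene-7,8-diol, via 7-hydroperoxide 4 (not isolated)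
Conditions: O2, TPP (cat.), white LED, CH2Cl2, −20 °C; then PPh3, −20 °C → rt
Reagents that add atoms: dioxygen O=O
Why: Schenck ene reaction of singlet oxygen on the only olefin present, directed by hydrogen bonding to the allylic hydroxyl in the A(1,3)-minimised rotamer, so that oxygen adds to C7 syn to the C8–OH (7S, a temporary centre) and a methyl hydrogen is abstracted to unmask the isopropenyl group; PPh3 then reduces the hydroperoxide.

Step 4
Reactants: 5 (1R,4R,5R,7S,8S,10R)-1,10:4,5-diepoxygermacr-11(13)-ene-7,8-diol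
Product: 6 (1R,4R,5R,7S,8S,10R)-1,10:4,5-diepoxy-7-hydroxygermacr-11(13)-en-8-yl tiglate
Conditions: tiglic anhydride, DMAP (cat.), Et3N, CH2Cl2, 0 °C → rt
Reagents that add atoms: tiglic anhydride C/C=C(\C)C(=O)OC(=O)/C(C)=C/C
Why: DMAP-catalysed acylation takes the secondary C8 hydroxyl and leaves the tertiary C7 hydroxyl, with retention at C8.

Step 5
Reactants: 6 (1R,4R,5R,7S,8S,10R)-1,10:4,5-diepoxy-7-hydroxygermacr-11(13)-en-8-yl tiglate
Product: 8 (1R,4R,5R,7S,8S,10R)-1,10:4,5-diepoxy-7-hydroxy-12-oxogermacr-11(13)-en-8-yl tiglate, via allylic alcohol 7 (not isolated)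
Conditions: SeO2 (30 mol%), t-BuOOH, CH2Cl2, 0 °C → rt; then MnO2, CH2Cl2, rt
Reagents that add atoms: tert-butyl hydroperoxide CC(C)(C)OO; selenium dioxide (oxygen carrier) O=[Se]=O
Why: Sharpless–Riley allylic oxidation (ene reaction then [2,3]-shift) can only reach the C12 methyl because C7 is quaternary and the tiglate olefin is electron-poor, and MnO2 then oxidises the primary allylic alcohol to the enal.

Step 6
Reactants: 8 (1R,4R,5R,7S,8S,10R)-1,10:4,5-diepoxy-7-hydroxy-12-oxogermacr-11(13)-en-8-yl tiglate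
Product: 9 (1R,4R,5R,6Z,8S,10R)-1,10:4,5-diepoxy-12-oxogermacra-6,11(13)-dien-8-yl tiglate
Conditions: Burgess reagent, THF, 50 °C
Reagents that add atoms: none
Why: Burgess syn-dehydration of the tertiary carbinol is expected to run toward the C6 methylene and away from the acyloxy-bearing C8 (as 5-hydroxy-6-acyloxy steroids do), giving the cis (6Z) ring olefin, the less strained geometry in the ten-membered ring.

Step 7
Reactants: 9 (1R,4R,5R,6Z,8S,10R)-1,10:4,5-diepoxy-12-oxogermacra-6,11(13)-dien-8-yl tiglate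
Product: 10 (1R,4R,5R,6Z,8S,10R)-1,10:4,5-diepoxy-8-tigloyloxygermacra-6,11(13)-dien-12-oic acid
Conditions: NaClO2, NaH2PO4, 2-methyl-2-butene, t-BuOH/H2O, 0 °C
Reagents that add atoms: sodium chlorite [Na+].[O-]Cl=O
Why: Pinnick oxidation converts the enal to the acid under buffered conditions, with the scavenger removing HOCl so that the diene, oxiranes and esters survive.

Step 8
Reactants: 10 (1R,4R,5R,6Z,8S,10R)-1,10:4,5-diepoxy-8-tigloyloxygermacra-6,11(13)-dien-12-oic acid
Product: 11 (1R,4R,5R,6S,8S,10R)-13-acetoxy-1,10:4,5-diepoxy-8-tigloyloxygermacr-7(11)-en-12,6-olide (CNP0251711.1)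
Conditions: Pd(OAc)2 (10 mol%), 1,4-benzoquinone (2 equiv), LiOAc (20 mol%), AcOH (10 equiv), acetone, 25 °C
Reagents that add atoms: acetic acid CC(=O)O
Why: Proposed new method: Pd(II)-catalysed oxidative 1,4-acetoxy-lactonization of a 2-carboxy-1,3-diene, in which the palladium carboxylate adds across C6=C7 (syn-carboxypalladation, 5-endo, as in Pd(II) cyclisations of 3-alkenoic acids) on the ring face not covered by the transannular chain, forming the C6–O bond and setting 6S, the resulting allyl-palladium over C7–C11–C13 is captured by acetate at the unhindered primary terminus C13 so that the new tetrasubstituted olefin lands at C7=C11 in conjugation with the lactone, and benzoquinone/AcOH reoxidises Pd(0); the closest known reaction type is the Pd(II)/benzoquinone 1,4-diacetoxylation and 1,4-acyloxy-lactonization of conjugated dienes, not yet shown for a carboxyl group on C2 of the diene or for butenolide formation.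

## Compound list

1 | germacrone, (3E,7E)-3,7-dimethyl-10-(propan-2-ylidene)cyclodeca-3,7-dien-1-one | O=C1C/C(C)=C/CC/C(C)=C/CC1=C(C)C | starting material
2 | (1R,4R,5R,10R)-1,10:4,5-diepoxygermacr-7(11)-en-8-one | O=C1C[C@@]2(C)O[C@@H]2CC[C@@]2(C)O[C@@H]2CC1=C(C)C | intermediate
3 | (1R,4R,5R,8S,10R)-1,10:4,5-diepoxygermacr-7(11)-en-8-ol | O[C@H]1C[C@@]2(C)O[C@@H]2CC[C@@]2(C)O[C@@H]2CC1=C(C)C | intermediate
4 | (1R,4R,5R,7S,8S,10R)-7-hydroperoxy-1,10:4,5-diepoxygermacr-11(13)-en-8-ol | O[C@H]1C[C@@]2(C)O[C@@H]2CC[C@@]2(C)O[C@@H]2C[C@]1(OO)C(C)=C | intermediate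
5 | (1R,4R,5R,7S,8S,10R)-1,10:4,5-diepoxygermacr-11(13)-ene-7,8-diol | O[C@H]1C[C@@]2(C)O[C@@H]2CC[C@@]2(C)O[C@@H]2C[C@]1(O)C(C)=C | intermediate
6 | (1R,4R,5R,7S,8S,10R)-1,10:4,5-diepoxy-7-hydroxygermacr-11(13)-en-8-yl tiglate | C/C=C(\C)C(=O)O[C@H]1C[C@@]2(C)O[C@@H]2CC[C@@]2(C)O[C@@H]2C[C@]1(O)C(C)=C | intermediate
7 | (1R,4R,5R,7S,8S,10R)-1,10:4,5-diepoxy-7,12-dihydroxygermacr-11(13)-en-8-yl tiglate | C/C=C(\C)C(=O)O[C@H]1C[C@@]2(C)O[C@@H]2CC[C@@]2(C)O[C@@H]2C[C@]1(O)C(CO)=C | intermediate
8 | (1R,4R,5R,7S,8S,10R)-1,10:4,5-diepoxy-7-hydroxy-12-oxogermacr-11(13)-en-8-yl tiglate | C/C=C(\C)C(=O)O[C@H]1C[C@@]2(C)O[C@@H]2CC[C@@]2(C)O[C@@H]2C[C@]1(O)C(C=O)=C | intermediate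
9 | (1R,4R,5R,6Z,8S,10R)-1,10:4,5-diepoxy-12-oxogermacra-6,11(13)-dien-8-yl tiglate | C/C=C(\C)C(=O)O[C@H]1C[C@@]2(C)O[C@@H]2CC[C@@]2(C)O[C@@H]2/C=C1/C(C=O)=C | intermediate
10 | (1R,4R,5R,6Z,8S,10R)-1,10:4,5-diepoxy-8-tigloyloxygermacra-6,11(13)-dien-12-oic acid | C/C=C(\C)C(=O)O[C@H]1C[C@@]2(C)O[C@@H]2CC[C@@]2(C)O[C@@H]2/C=C1/C(C(=O)O)=C | intermediate
11 | (1R,4R,5R,6S,8S,10R)-13-acetoxy-1,10:4,5-diepoxy-8-tigloyloxygermacr-7(11)-en-12,6-olide (CNP0251711.1) | C/C=C(\C)C(=O)O[C@H]1C[C@@]2(C)O[C@@H]2CC[C@@]2(C)O[C@@H]2[C@H]2OC(=O)C(COC(C)=O)=C12 | target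

## Step count and risk

Total step count: 8. Longest linear sequence: 8 (fully linear from germacrone).

The three steps most likely to fail are 8, 6 and 1.

Step 8 is the proposed new step. The cross-conjugated diene may not engage Pd(II), the vinyl oxirane may be ionised by transient Pd(0), and the face selectivity at C6 is untested. The fallback uses known chemistry and sets out from 10: reversible iodolactonization (I2, MeCN, 0 °C, dark) followed by allylic equilibration gives the conjugated iodolactone F8, and displacement of the primary allylic iodide with AgOAc in AcOH/DMF comes back to the route at 11.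

Step 6 may lose H-8 instead of H-6 (giving an enol tiglate) or give the trans ring olefin. The fallback dehydrates while C8 is a ketone, so that C6 is the only carbon that can lose a proton. It sets out from 5: SeO2 (cat.)/t-BuOOH gives triol F3, and Dess–Martin periodinane oxidises its primary allylic and C8 hydroxyls to keto enal F4. Burgess reagent then gives dienone aldehyde F5, and Pinnick oxidation gives keto acid F6. Luche reduction (NaBH4, CeCl3, MeOH, −40 °C) gives hydroxy acid F7, with any 8R epimer removed by chromatography. Tiglic anhydride/DMAP with bicarbonate work-up (cleaving the mixed anhydride) comes back to the route at 10.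

Step 1 may give incomplete facial control or stop at the mono-epoxide, and the β,γ-epoxy ketone is base-sensitive. The fallback replaces asymmetric catalysis by racemic epoxidation and a diastereomer split. It sets out from 1: mCPBA (2.2 equiv), NaHCO3, CH2Cl2, 0 °C gives 2 together with its enantiomer, diepoxy ketone F1. The CBS reduction of step 2 on this racemate is catalyst-controlled to 8S for both antipodes, so it gives 3 and the diastereomeric alcohol F2. These are separated on silica, and the route is rejoined at 3.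

## Further compounds

F1 | step 1 | (1S,4S,5S,10S)-1,10:4,5-diepoxygermacr-7(11)-en-8-one | O=C1C[C@]2(C)O[C@H]2CC[C@]2(C)O[C@H]2CC1=C(C)C
F2 | step 1 | (1S,4S,5S,8S,10S)-1,10:4,5-diepoxygermacr-7(11)-en-8-ol | O[C@H]1C[C@]2(C)O[C@H]2CC[C@]2(C)O[C@H]2CC1=C(C)C
F3 | step 6 | (1R,4R,5R,7S,8S,10R)-1,10:4,5-diepoxygermacr-11(13)-ene-7,8,12-triol | O[C@H]1C[C@@]2(C)O[C@@H]2CC[C@@]2(C)O[C@@H]2C[C@]1(O)C(CO)=C
F4 | step 6 | (1R,4R,5R,7S,10R)-1,10:4,5-diepoxy-7-hydroxy-8-oxogermacr-11(13)-en-12-al | O=C1C[C@@]2(C)O[C@@H]2CC[C@@]2(C)O[C@@H]2C[C@]1(O)C(C=O)=C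
F5 | step 6 | (1R,4R,5R,6Z,10R)-1,10:4,5-diepoxy-8-oxogermacra-6,11(13)-dien-12-al | O=C1C[C@@]2(C)O[C@@H]2CC[C@@]2(C)O[C@@H]2/C=C1/C(C=O)=C
F6 | step 6 | (1R,4R,5R,6Z,10R)-1,10:4,5-diepoxy-8-oxogermacra-6,11(13)-dien-12-oic acid | O=C1C[C@@]2(C)O[C@@H]2CC[C@@]2(C)O[C@@H]2/C=C1/C(C(=O)O)=C
F7 | step 6 | (1R,4R,5R,6Z,8S,10R)-1,10:4,5-diepoxy-8-hydroxygermacra-6,11(13)-dien-12-oic acid | O[C@H]1C[C@@]2(C)O[C@@H]2CC[C@@]2(C)O[C@@H]2/C=C1/C(C(=O)O)=C
F8 | step 8 | (1R,4R,5R,6S,8S,10R)-1,10:4,5-diepoxy-13-iodo-8-tigloyloxygermacr-7(11)-en-12,6-olide | C/C=C(\C)C(=O)O[C@H]1C[C@@]2(C)O[C@@H]2CC[C@@]2(C)O[C@@H]2[C@H]2OC(=O)C(CI)=C12
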